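**Retrosynthetic overview**

1. The target comes from a 6-hydroxy C17 methyl ester by saponification and acetylation; the (12E)-diene comes from a C12 aldehyde by two Wittig reactions; the axial C6–OH comes from Luche reduction of a 6-oxo-7-en-17-oate.
2. Enabling feature: in ring B (C5–C10) the C6 oxygen and the C17 carboxyl on C8 are separated by C7 alone, C6(=O)–C7–C8(CO2R). This γ-oxo ester is what one-carbon homologation of a β-keto ester delivers, so C7 is excised and ring B is first made as the cyclopentanone C5–C6–C8–C9–C10 carrying its β-keto ester.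
3. That hydrindanone arises by a 4π (Nazarov) closure of the C9–C10 bond in an alkylidene β-keto ester assembled from β-cyclocitral (ring A), methyl acetate and a three-carbon aldehyde.
4. Ring order: ring A purchased; five-membered precursor of ring B (step 4); ring B by zinc-carbenoid ring expansion with thermodynamic funnelling of the C5/C8 epimers (step 5).

Key step: step 5

Remark: locants C1–C20 are labdane numbers (naphthalene C1 = C9, C2 = C8, C3 = C7, C4 = C6, C4a = C5, C8a = C10; C17 = carboxyl carbon on C8; C20 = methyl on C10); compounds 5 and 17 are taken as purchased.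

**Route**

Step 1
Reactants: 1 β-cyclocitral (2,6,6-trimethylcyclohex-1-ene-1-carbaldehyde); 2 methyl acetate
Product: 3 methyl 3-hydroxy-3-(2,6,6-trimethylcyclohex-1-en-1-yl)propanoate (racemic)
Conditions: LDA, THF, −78 °C; then 1; then H2O
Reagents that add atoms: none
Why: Aldol addition of the lithium enolate of 2 to the hindered, non-enolisable aldehyde 1 should be clean; the carbinol centre is racemic and is erased in step 2.

Step 2
Reactants: 3 methyl 3-hydroxy-3-(2,6,6-trimethylcyclohex-1-en-1-yl)propanoate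
Product: 4 methyl 3-oxo-3-(2,6,6-trimethylcyclohex-1-en-1-yl)propanoate
Conditions: Dess–Martin periodinane, CH2Cl2, rt
Reagents that add atoms: none
Why: Dess–Martin oxidation of the allylic β-hydroxy ester should give the β-keto ester without touching the tetrasubstituted alkene.

Step 3
Reactants: 4 methyl 3-oxo-3-(2,6,6-trimethylcyclohex-1-en-1-yl)propanoate; 5 3-[(tert-butyldimethylsilyl)oxy]propanal
Product: 6 methyl 5-[(tert-butyldimethylsilyl)oxy]-2-(2,6,6-trimethylcyclohex-1-ene-1-carbonyl)pent-2-enoate (E/Z mixture)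
Conditions: piperidine (cat.), AcOH (cat.), 4 Å MS, CH2Cl2, 0 °C to rt
Reagents that add atoms: none
Why: Knoevenagel condensation at the doubly activated methylene (future C8); the E/Z mixture does not matter because the isomers should interconvert under the Lewis acid of step 4.

Step 4
Reactants: 6 methyl 5-[(tert-butyldimethylsilyl)oxy]-2-(2,6,6-trimethylcyclohex-1-ene-1-carbonyl)pent-2-enoate
Product: 8 methyl (3R,3aS)-3-{2-[(tert-butyldimethylsilyl)oxy]ethyl}-3a,7,7-trimethyl-1-oxooctahydro-1H-indene-2-carboxylate (C2/C7a epimer mixture; side chain cis to the 3a-methyl), via triethylsilyl enol ether 7 (not isolated)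
Conditions: Sc(OTf)3 (10 mol%), iPr-pybox (12 mol%, enantiomer selected in a screen to give 10S), Et3SiH (3 equiv), CH2Cl2, −20 °C to rt; then aq. citric acid, THF
Reagents that add atoms: none
Why: Proposed new method: an enantioselective, hydride-interrupted Nazarov cyclisation, in which two-point binding of the β-keto ester to the chiral Sc(OTf)3–pybox Lewis acid polarises the dienone, conrotatory 4π closure through the Z-alkylidene (chain anti to the ketone, hence outside, as is C1 of ring A) forms C9–C10 with the side chain cis to the C20 methyl, the ligand biases the sense of conrotation and so the absolute configuration at C9 and C10, and, because neither C4 nor C10 carries hydrogen, the tertiary oxyallyl terminus C5 cannot terminate by elimination on its own side and should instead be captured by Et3SiH, the silyl group passing to the enolate oxygen (7) and releasing the catalyst, while C5 and C8 are deliberately left uncontrolled; the closest known reaction types are the chiral-Lewis-acid-catalysed Nazarov cyclisation of 2-alkoxycarbonyl dienones and the reductive (Et3SiH-interrupted) Nazarov cyclisation.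

Step 5
Reactants: 8 methyl (3R,3aS)-3-{2-[(tert-butyldimethylsilyl)oxy]ethyl}-3a,7,7-trimethyl-1-oxooctahydro-1H-indene-2-carboxylate (epimer mixture)
Product: 11 methyl (1R,2S,4aR,8aS)-1-{2-[(tert-butyldimethylsilyl)oxy]ethyl}-5,5,8a-trimethyl-4-oxodecahydronaphthalene-2-carboxylate (trans-fused), via zinc cyclopropanolate 9 (not isolated), via keto ester epimer mixture 10 (not isolated)
Conditions: Et2Zn, CH2I2, CH2Cl2, 0 °C to rt; H2O work-up; then NaOMe (cat.), MeOH, rt
Reagents that add atoms: diiodomethane, ICI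
Why: Et2Zn converts all four C5/C8 epimers of 8 and its enol into zinc enolates that differ only at C5, whose C8 attacks the carbenoid EtZnCH2I and closes onto the C6 carbonyl to give the donor–acceptor zinc cyclopropanolate 9; cleavage of the C6–C8 bond shared by the three- and five-membered rings, the only cleavage that returns a ketone and an ester-stabilised zinc enolate, inserts C7 and opens ring B out to six atoms. The closest known reaction type is the zinc-carbenoid homologation of β-keto esters to γ-keto esters, which with cyclic 2-alkoxycarbonyl ketones is a one-carbon ring expansion. No ring is closed for good: the cyclopropane forms by 3-exo closure of the zinc homoenolate onto the ketone and is consumed in the same event. Protonation gives 10, and NaOMe then equilibrates the two enolisable centres, so that C5 should settle trans to the C20 methyl (the usual preference of a 1-decalone-type ring fusion) and C8 should take the equatorial ester, while C9 and C10 are not enolisable and keep the configuration from step 4. The step needs C-alkylation at C8 rather than at C5 or oxygen, which the doubly stabilised β-keto ester enolate secures, and fragmentation of the internal rather than an external cyclopropane bond, which the ester on C8 secures.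

Step 6
Reactants: 11 methyl (1R,2S,4aR,8aS)-1-{2-[(tert-butyldimethylsilyl)oxy]ethyl}-5,5,8a-trimethyl-4-oxodecahydronaphthalene-2-carboxylate
Product: 13 methyl (1S,4aR,8aS)-1-{2-[(tert-butyldimethylsilyl)oxy]ethyl}-5,5,8a-trimethyl-4-oxo-1,4,4a,5,6,7,8,8a-octahydronaphthalene-2-carboxylate, via trimethylsilyl enol ether 12 (not isolated)
Conditions: LiHMDS, TMSCl, THF, −78 °C; then Pd(OAc)2, MeCN, rt
Reagents that add atoms: none
Why: Saegusa–Ito oxidation: kinetic deprotonation at the C7 methylene (C5 is flanked by two quaternary carbons) gives 12, and Pd(OAc)2 then removes the C8 hydrogen; desaturation can only run towards C8 because C4 and C10 carry no hydrogen.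

Step 7
Reactants: 13 methyl (1S,4aR,8aS)-1-{2-[(tert-butyldimethylsilyl)oxy]ethyl}-5,5,8a-trimethyl-4-oxo-1,4,4a,5,6,7,8,8a-octahydronaphthalene-2-carboxylate
Product: 14 methyl (1S,4S,4aR,8aS)-1-{2-[(tert-butyldimethylsilyl)oxy]ethyl}-4-hydroxy-5,5,8a-trimethyl-1,4,4a,5,6,7,8,8a-octahydronaphthalene-2-carboxylate
Conditions: NaBH4, CeCl3·7H2O, MeOH, −78 °C
Reagents that add atoms: none
Why: Luche reduction should give 1,2-reduction of the enone only; hydride approaches C6 from the face opposite the axial C20 and C4 methyl groups, so the new alcohol is axial and cis to C20 (6S).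

Step 8
Reactants: 14 methyl (1S,4S,4aR,8aS)-1-{2-[(tert-butyldimethylsilyl)oxy]ethyl}-4-hydroxy-5,5,8a-trimethyl-1,4,4a,5,6,7,8,8a-octahydronaphthalene-2-carboxylate
Product: 15 methyl (1S,4S,4aR,8aS)-4-hydroxy-1-(2-hydroxyethyl)-5,5,8a-trimethyl-1,4,4a,5,6,7,8,8a-octahydronaphthalene-2-carboxylate
Conditions: HF·pyridine, THF, 0 °C to rt
Reagents that add atoms: none
Why: Fluoride cleavage of the primary silyl ether under non-basic conditions should leave the allylic alcohol and the enoate untouched.

Step 9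
Reactants: 15 methyl (1S,4S,4aR,8aS)-4-hydroxy-1-(2-hydroxyethyl)-5,5,8a-trimethyl-1,4,4a,5,6,7,8,8a-octahydronaphthalene-2-carboxylate
Product: 16 methyl (1S,4S,4aR,8aS)-4-hydroxy-5,5,8a-trimethyl-1-(2-oxoethyl)-1,4,4a,5,6,7,8,8a-octahydronaphthalene-2-carboxylate
Conditions: TEMPO (cat.), PhI(OAc)2, CH2Cl2, rt
Reagents that add atoms: none
Why: Oxoammonium (TEMPO/PhI(OAc)2) oxidation is selective for the unhindered primary alcohol over the hindered axial secondary allylic alcohol and stops at the aldehyde.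

Step 10
Reactants: 16 methyl (1S,4S,4aR,8aS)-4-hydroxy-5,5,8a-trimethyl-1-(2-oxoethyl)-1,4,4a,5,6,7,8,8a-octahydronaphthalene-2-carboxylate; 17 2-(triphenylphosphoranylidene)propanal
Product: 18 methyl (1S,4S,4aR,8aS)-4-hydroxy-5,5,8a-trimethyl-1-[(2E)-3-methyl-4-oxobut-2-en-1-yl]-1,4,4a,5,6,7,8,8a-octahydronaphthalene-2-carboxylate
Conditions: toluene, 80 °C
Reagents that add atoms: none
Why: Wittig olefination with the formyl-stabilised ylide 17 is E-selective and should give the trisubstituted (12E)-enal.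

Step 11
Reactants: 18 methyl (1S,4S,4aR,8aS)-4-hydroxy-5,5,8a-trimethyl-1-[(2E)-3-methyl-4-oxobut-2-en-1-yl]-1,4,4a,5,6,7,8,8a-octahydronaphthalene-2-carboxylate
Product: 19 methyl (1S,4S,4aR,8aS)-4-hydroxy-5,5,8a-trimethyl-1-[(2E)-3-methylpenta-2,4-dien-1-yl]-1,4,4a,5,6,7,8,8a-octahydronaphthalene-2-carboxylate
Conditions: Ph3PCH3Br, KOtBu, THF, 0 °C; then 18, 0 °C to rt
Reagents that add atoms: methyltriphenylphosphonium bromide, C[P+](c1ccccc1)(c1ccccc1)c1ccccc1.[Br-]
Why: Wittig methylenation of the enal (excess ylide covers the free hydroxyl) completes the diene without disturbing the C12 alkene geometry.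

Step 12
Reactants: 19 methyl (1S,4S,4aR,8aS)-4-hydroxy-5,5,8a-trimethyl-1-[(2E)-3-methylpenta-2,4-dien-1-yl]-1,4,4a,5,6,7,8,8a-octahydronaphthalene-2-carboxylate
Product: 20 (1S,4S,4aR,8aS)-4-hydroxy-5,5,8a-trimethyl-1-[(2E)-3-methylpenta-2,4-dien-1-yl]-1,4,4a,5,6,7,8,8a-octahydronaphthalene-2-carboxylic acid
Conditions: LiOH, THF/MeOH/H2O, 50 °C; then aq. HCl to pH 3
Reagents that add atoms: lithium hydroxide, [Li+].[OH-]
Why: Saponification of the methyl ester; C9 is not vinylogously acidic with respect to the enoate, and the trans relation of C6–OH and C17 across C7=C8 precludes lactonisation.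

Step 13
Reactants: 20 (1S,4S,4aR,8aS)-4-hydroxy-5,5,8a-trimethyl-1-[(2E)-3-methylpenta-2,4-dien-1-yl]-1,4,4a,5,6,7,8,8a-octahydronaphthalene-2-carboxylic acid
Product: 21 (1S,4S,4aR,8aS)-4-(acetyloxy)-5,5,8a-trimethyl-1-[(2E)-3-methylpenta-2,4-dien-1-yl]-1,4,4a,5,6,7,8,8a-octahydronaphthalene-2-carboxylic acid
Conditions: Ac2O, DMAP, pyridine, CH2Cl2, rt to 40 °C; aq. NaHCO3 work-up, then acidify
Reagents that add atoms: acetic anhydride, CC(=O)OC(C)=O
Why: DMAP-catalysed acetylation of the hindered axial C6 alcohol; the transient mixed anhydride at C17 is hydrolysed in the aqueous work-up.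

**Compound list**

1 | β-cyclocitral (2,6,6-trimethylcyclohex-1-ene-1-carbaldehyde) | CC1=C(C=O)C(C)(C)CCC1 | starting material
2 | methyl acetate | COC(C)=O | starting material
3 | methyl 3-hydroxy-3-(2,6,6-trimethylcyclohex-1-en-1-yl)propanoate (racemic) | COC(=O)CC(O)C1=C(C)CCCC1(C)C | intermediate
4 | methyl 3-oxo-3-(2,6,6-trimethylcyclohex-1-en-1-yl)propanoate | COC(=O)CC(=O)C1=C(C)CCCC1(C)C | intermediate
5 | 3-[(tert-butyldimethylsilyl)oxy]propanal | CC(C)(C)[Si](C)(C)OCCC=O | starting material
6 | methyl 5-[(tert-butyldimethylsilyl)oxy]-2-(2,6,6-trimethylcyclohex-1-ene-1-carbonyl)pent-2-enoate (E/Z mixture) | COC(=O)C(=CCCO[Si](C)(C)C(C)(C)C)C(=O)C1=C(C)CCCC1(C)C | intermediate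
7 | methyl (3S,3aS)-3-{2-[(tert-butyldimethylsilyl)oxy]ethyl}-3a,7,7-trimethyl-1-[(triethylsilyl)oxy]-3a,4,5,6,7,7a-hexahydro-3H-indene-2-carboxylate (C7a epimers; triethylsilyl enol ether of 8) | CC(C)(C)[Si](C)(C)OCC[C@@H]1C(C(=O)OC)=C(O[Si](CC)(CC)CC)C2C(C)(C)CCC[C@@]12C | intermediate (not isolated)
8 | methyl (3R,3aS)-3-{2-[(tert-butyldimethylsilyl)oxy]ethyl}-3a,7,7-trimethyl-1-oxooctahydro-1H-indene-2-carboxylate (side chain cis to the 3a-methyl; epimers at C2 and C7a) | CC(C)(C)[Si](C)(C)OCC[C@@H]1C(C(=O)OC)C(=O)C2C(C)(C)CCC[C@@]12C | intermediate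
9 | ethylzinc cyclopropanolate of 8: a CH2 (C7) bridges C6 (bearing O–ZnEt) and C8 (bearing CO2Me); C9 and C10 configured as in 8 | CC(C)(C)[Si](C)(C)OCC[C@@H]1C2(C(=O)OC)CC2(O[Zn]CC)C3C(C)(C)CCC[C@@]13C | intermediate (not isolated)
10 | methyl (1R,8aS)-1-{2-[(tert-butyldimethylsilyl)oxy]ethyl}-5,5,8a-trimethyl-4-oxodecahydronaphthalene-2-carboxylate (epimers at C2 and C4a) | CC(C)(C)[Si](C)(C)OCC[C@@H]1C(C(=O)OC)CC(=O)C2C(C)(C)CCC[C@@]12C | intermediate (not isolated)
11 | methyl (1R,2S,4aR,8aS)-1-{2-[(tert-butyldimethylsilyl)oxy]ethyl}-5,5,8a-trimethyl-4-oxodecahydronaphthalene-2-carboxylate (trans-fused, ester equatorial) | CC(C)(C)[Si](C)(C)OCC[C@@H]1[C@@H](C(=O)OC)CC(=O)[C@@H]2C(C)(C)CCC[C@@]12C | intermediate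
12 | methyl (1R,2R,4aR,8aS)-1-{2-[(tert-butyldimethylsilyl)oxy]ethyl}-5,5,8a-trimethyl-4-[(trimethylsilyl)oxy]-1,2,4a,5,6,7,8,8a-octahydronaphthalene-2-carboxylate (C6=C7 silyl enol ether of 11) | CC(C)(C)[Si](C)(C)OCC[C@@H]1[C@@H](C(=O)OC)C=C(O[Si](C)(C)C)[C@@H]2C(C)(C)CCC[C@@]12C | intermediate (not isolated)
13 | methyl (1S,4aR,8aS)-1-{2-[(tert-butyldimethylsilyl)oxy]ethyl}-5,5,8a-trimethyl-4-oxo-1,4,4a,5,6,7,8,8a-octahydronaphthalene-2-carboxylate | CC(C)(C)[Si](C)(C)OCC[C@@H]1C(C(=O)OC)=CC(=O)[C@@H]2C(C)(C)CCC[C@@]12C | intermediate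
14 | methyl (1S,4S,4aR,8aS)-1-{2-[(tert-butyldimethylsilyl)oxy]ethyl}-4-hydroxy-5,5,8a-trimethyl-1,4,4a,5,6,7,8,8a-octahydronaphthalene-2-carboxylate | CC(C)(C)[Si](C)(C)OCC[C@@H]1C(C(=O)OC)=C[C@H](O)[C@@H]2C(C)(C)CCC[C@@]12C | intermediate
15 | methyl (1S,4S,4aR,8aS)-4-hydroxy-1-(2-hydroxyethyl)-5,5,8a-trimethyl-1,4,4a,5,6,7,8,8a-octahydronaphthalene-2-carboxylate | OCC[C@@H]1C(C(=O)OC)=C[C@H](O)[C@@H]2C(C)(C)CCC[C@@]12C | intermediate
16 | methyl (1S,4S,4aR,8aS)-4-hydroxy-5,5,8a-trimethyl-1-(2-oxoethyl)-1,4,4a,5,6,7,8,8a-octahydronaphthalene-2-carboxylate | O=CC[C@@H]1C(C(=O)OC)=C[C@H](O)[C@@H]2C(C)(C)CCC[C@@]12C | intermediate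
17 | 2-(triphenylphosphoranylidene)propanal | CC(C=O)=P(c1ccccc1)(c1ccccc1)c1ccccc1 | starting material
18 | methyl (1S,4S,4aR,8aS)-4-hydroxy-5,5,8a-trimethyl-1-[(2E)-3-methyl-4-oxobut-2-en-1-yl]-1,4,4a,5,6,7,8,8a-octahydronaphthalene-2-carboxylate | O=C/C(C)=C/C[C@@H]1C(C(=O)OC)=C[C@H](O)[C@@H]2C(C)(C)CCC[C@@]12C | intermediate
19 | methyl (1S,4S,4aR,8aS)-4-hydroxy-5,5,8a-trimethyl-1-[(2E)-3-methylpenta-2,4-dien-1-yl]-1,4,4a,5,6,7,8,8a-octahydronaphthalene-2-carboxylate | C=C/C(C)=C/C[C@@H]1C(C(=O)OC)=C[C@H](O)[C@@H]2C(C)(C)CCC[C@@]12C | intermediate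
20 | (1S,4S,4aR,8aS)-4-hydroxy-5,5,8a-trimethyl-1-[(2E)-3-methylpenta-2,4-dien-1-yl]-1,4,4a,5,6,7,8,8a-octahydronaphthalene-2-carboxylic acid | C=C/C(C)=C/C[C@@H]1C(C(=O)O)=C[C@H](O)[C@@H]2C(C)(C)CCC[C@@]12C | intermediate
21 | (1S,4S,4aR,8aS)-4-(acetyloxy)-5,5,8a-trimethyl-1-[(2E)-3-methylpenta-2,4-dien-1-yl]-1,4,4a,5,6,7,8,8a-octahydronaphthalene-2-carboxylic acid [labdane numbering: (5R,6S,9S,10S,12E)] | C=C/C(C)=C/C[C@@H]1C(C(=O)O)=C[C@H](OC(C)=O)[C@@H]2C(C)(C)CCC[C@@]12C | target

**Step count and risks**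

Total step count: 13. Longest linear sequence: 13 steps (from 1 or 2 to 21).

Steps most likely to fail:

1. Step 4 (Proposed new method). Three processes may defeat it: direct conjugate hydrosilylation of the alkylidene β-keto ester before electrocyclisation; loss of the C9 proton, a 1,2-methyl shift or capture by the silyl ether oxygen outrunning hydride delivery to the hindered C5; and insufficient bias of the sense of conrotation by the catalyst. The fallback uses known chemistry, sets out from 4 and returns at 8. DMAP-catalysed transesterification of 4 with 8-phenylmenthol (of the enantiomeric series that leads to 8) in refluxing toluene should give the 8-phenylmenthyl β-keto ester F1. Knoevenagel condensation with 5 under the conditions of step 3 gives the alkylidene β-keto ester F2. A stoichiometric reductive Nazarov cyclisation (BF3·OEt2, Et3SiH, CH2Cl2, −78 °C to rt) then gives the 8-phenylmenthyl hydrindanone ester F3; the auxiliary biases the sense of conrotation and the (3R,3aS) diastereomer is separated by chromatography. DMAP-catalysed methanolysis of F3 in refluxing MeOH/toluene returns 8 and the auxiliary.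

2. Step 5 (key step). Carbenoid attack on the enolate next to the neopentyl-type ketone may be slow, so that over-alkylation (α-methylation of the product enolate) competes, and equilibration at the hindered C5 may be incomplete. The fallback sets out from 8 and returns at 11. C-alkylation of 8 (NaH, CH2Br2, THF/HMPA) gives the 2-(bromomethyl) β-keto ester F4. Bu3SnH/AIBN (benzene, 80 °C) then triggers a Dowd–Beckwith ring expansion: 3-exo attack of the primary radical on the C6 ketone, β-scission of the C6–C8 bond and reduction of the ester-stabilised C8 radical. This gives the keto ester mixture 10, which NaOMe in MeOH equilibrates to 11.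

3. Step 12. Acyl substitution at the hindered, conjugated C17 ester may be slow, and forcing conditions invite conjugate addition of hydroxide or methoxide to the enoate. The fallback sets out from 19 and returns at 20. DIBAL-H (CH2Cl2, −78 °C) reduces the ester to the allylic diol F5. TEMPO/PhI(OAc)2 oxidises only the primary allylic alcohol, giving the hydroxy enal F6. Pinnick oxidation (NaClO2, NaH2PO4, 2-methyl-2-butene, t-BuOH/H2O) then gives 20.

Further compounds
F1 | step 4 | 8-phenylmenthyl 3-oxo-3-(2,6,6-trimethylcyclohex-1-en-1-yl)propanoate (one enantiomer; the SMILES of F1–F3 omit the stereocentres of the auxiliary) | CC1=C(C(=O)CC(=O)OC2CC(C)CCC2C(C)(C)c3ccccc3)C(C)(C)CCC1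
F2 | step 4 | 8-phenylmenthyl 5-[(tert-butyldimethylsilyl)oxy]-2-(2,6,6-trimethylcyclohex-1-ene-1-carbonyl)pent-2-enoate (E/Z mixture) | CC1=C(C(=O)C(=CCCO[Si](C)(C)C(C)(C)C)C(=O)OC2CC(C)CCC2C(C)(C)c3ccccc3)C(C)(C)CCC1
F3 | step 4 | 8-phenylmenthyl (3R,3aS)-3-{2-[(tert-butyldimethylsilyl)oxy]ethyl}-3a,7,7-trimethyl-1-oxooctahydro-1H-indene-2-carboxylate (epimers at C2 and C7a) | CC(C)(C)[Si](C)(C)OCC[C@@H]1C(C(=O)OC3CC(C)CCC3C(C)(C)c4ccccc4)C(=O)C2C(C)(C)CCC[C@@]12C
F4 | step 5 | methyl 2-(bromomethyl)-3-{2-[(tert-butyldimethylsilyl)oxy]ethyl}-3a,7,7-trimethyl-1-oxooctahydro-1H-indene-2-carboxylate (C3 and C3a configured as in 8; epimers at C2 and C7a) | CC(C)(C)[Si](C)(C)OCC[C@@H]1C(CBr)(C(=O)OC)C(=O)C2C(C)(C)CCC[C@@]12C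
F5 | step 12 | (1S,4S,4aS,8aR)-3-(hydroxymethyl)-8,8,4a-trimethyl-4-[(2E)-3-methylpenta-2,4-dien-1-yl]-1,4,4a,5,6,7,8,8a-octahydronaphthalen-1-ol (the C17 carbinol of 19; labdane 5R,6S,9S,10S) | C=C/C(C)=C/C[C@@H]1C(CO)=C[C@H](O)[C@@H]2C(C)(C)CCC[C@@]12C
F6 | step 12 | (1S,4S,4aR,8aS)-4-hydroxy-5,5,8a-trimethyl-1-[(2E)-3-methylpenta-2,4-dien-1-yl]-1,4,4a,5,6,7,8,8a-octahydronaphthalene-2-carbaldehyde | C=C/C(C)=C/C[C@@H]1C(C=O)=C[C@H](O)[C@@H]2C(C)(C)CCC[C@@]12C
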